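**Retrosynthetic overview**
1. The target, (2S)-3'-hydroxy-4',5',7,8-tetramethoxyflavanone, comes from its ring B benzyl ether by hydrogenolysis. Rings A and B are bought as arenes and ring C is the only ring formed, last.
2. Ring C is opened at C2–C3 and C4–C4a together: a formal inverse-demand [4+2] (asymmetric oxa-Povarov annulation) between an O-aryl oxocarbenium ion and ethoxyacetylene as a ketene equivalent, which also sets C2.
3. Enabling feature: in ring A, C4a–H is ortho to the ring oxygen O1 and para to the C7 methoxy group, while the other ortho position, C8, is blocked by OMe. Hence O1–C8a=C4a plus a cationic C2 is a 2-oxadiene, and the para-methoxy group of ring B stabilises that cation.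
4. The oxocarbenium precursor is the symmetric bis(2,3-dimethoxyphenyl) acetal of the ring B aldehyde (aldehyde, then benzal chloride, then double phenoxide displacement). Both leaving groups are identical, so ionisation can only give the wanted ion.

Key step: step 4

Assumption: the sense of induction of the ion-pairing catalyst in step 4 cannot be predicted from precedent, so the catalyst enantiomer meant is the one that delivers the (2S) product.

**Step 1**
Reactants: 1 3-hydroxy-4,5-dimethoxybenzaldehyde
Product: 2 3-(benzyloxy)-4,5-dimethoxybenzaldehyde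
Conditions: BnBr (1.1 equiv), K2CO3 (1.5 equiv), DMF, rt
Reagents that add atoms: benzyl bromide, BrCc1ccccc1
Why: Williamson ether synthesis on the only acidic OH; the benzyl ether should survive the acidic steps and is removed under neutral conditions at the end.

**Step 2**
Reactants: 2 3-(benzyloxy)-4,5-dimethoxybenzaldehyde
Product: 3 1-(benzyloxy)-5-(dichloromethyl)-2,3-dimethoxybenzene
Conditions: SOCl2 (1.5 equiv), DMF (10 mol%), CH2Cl2, 0 °C to rt; volatiles removed, used crude
Reagents that add atoms: thionyl chloride, ClS(Cl)=O
Why: Vilsmeier-type deoxygenative gem-dichlorination of an electron-rich aromatic aldehyde; the aryl ethers are inert to the reagent.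

**Step 3**
Reactants: 3 1-(benzyloxy)-5-(dichloromethyl)-2,3-dimethoxybenzene; 4 2,3-dimethoxyphenol
Product: 6 1-(benzyloxy)-5-[bis(2,3-dimethoxyphenoxy)methyl]-2,3-dimethoxybenzene, via alpha-chloro ether 5 (not isolated)
Conditions: 4 (2.3 equiv), NaH (2.3 equiv), DMF, 0 °C; then 3 in THF, 0 °C to rt
Reagents that add atoms: none
Why: twofold Williamson-type O-alkylation of the phenoxide by a benzal chloride, the classical route to diaryl acetals; the first displacement gives chloro ether 5, which ionises even more easily, so the reaction should run on to the acetal.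

**Step 4**
Reactants: 6 1-(benzyloxy)-5-[bis(2,3-dimethoxyphenoxy)methyl]-2,3-dimethoxybenzene; 7 ethoxyacetylene
Product: 10 (2S)-2-[3-(benzyloxy)-4,5-dimethoxyphenyl]-7,8-dimethoxy-2,3-dihydro-4H-chromen-4-one, via aryl oxocarbenium triflate 8 (not isolated), via 4-ethoxy-2H-chromene 9 (not isolated)
Conditions: chiral squaramide hydrogen-bond donor built from tert-leucine and a 2-(9-phenanthryl)pyrrolidine amide with a 3,5-bis(trifluoromethyl)anilino arm (10 mol%), Et3SiOTf (10 mol%), 7 (3 equiv, added over 2 h), t-BuOMe/toluene, −78 °C, dark; then 1 M HCl, THF, 0 °C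
Reagents that add atoms: water, O
Why: Proposed new method: Et3SiOTf (and then the TfOH returned in each turnover) ionises acetal 6 to the E-configured O-aryl oxocarbenium ion 8, whose triflate is held by the squaramide N–H groups so that the cation sits in the chiral pocket; the nucleophilic terminal carbon of 7 adds to the oxocarbenium carbon (C2–C3), the resulting ketene-oxonium carbon is captured at once by ring A carbon C4a (C4–C4a), rearomatisation gives 9 and the proton that ionises the next acetal, and dilute acid then hydrolyses the enol ether to the ketone. The closest known reaction types are the SnCl4-promoted oxa-Povarov reaction of aryl oxocarbenium ions with alkenes, the acid-catalysed addition of ynol ethers to acetal-derived oxocarbenium ions, and hydrogen-bond-donor ion-pair catalysis (with a silyl triflate or a sulfonic acid) of Mukaiyama additions to aryl acetals and of the aza-Povarov reaction; new is their combination on an O-aryl oxocarbenium ion with an ynol ether as the two-carbon partner. Ring C closes as a stepwise formal [4+2] of the cationic 2-oxadiene C4a=C8a–O1=C2 with the alkyne, the second bond forming by a 6-exo-dig Friedel–Crafts attack of C4a on the C=O+ bond of the ketene-oxonium ion, which leaves C3=C4 endocyclic. The C2 stereocentre is set in the first C–C bond formation by the catalyst alone (face selection on the ion-paired oxocarbenium ion, no substrate control) and is not touched by the mild hydrolysis. Regioselectivity is secured by the substrate, since C4a is the only free position ortho to O1 and is para to the C7 methoxy group, and C-trapping should beat O-trapping because the only internal oxygen could close only a strained four-membered oxete. Enantioselectivity and suppression of ynol ether oligomerisation (slow addition, low temperature) are the selectivities that have to be won.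

**Step 5**
Reactants: 10 (2S)-2-[3-(benzyloxy)-4,5-dimethoxyphenyl]-7,8-dimethoxy-2,3-dihydro-4H-chromen-4-one
Product: 11 (2S)-2-(3-hydroxy-4,5-dimethoxyphenyl)-7,8-dimethoxy-2,3-dihydro-4H-chromen-4-one
Conditions: H2 (1 atm), Pd/C (10 wt% palladium on carbon), EtOAc, rt, stopped after one equivalent of H2
Reagents that add atoms: none
Why: catalytic hydrogenolysis of an aryl benzyl ether; the neutral, base-free medium should leave the C2 stereocentre, which is labile only through base-induced retro-oxa-Michael opening, untouched.

**Compound list**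
1 | 3-hydroxy-4,5-dimethoxybenzaldehyde | COc1cc(C=O)cc(O)c1OC | starting material
2 | 3-(benzyloxy)-4,5-dimethoxybenzaldehyde | COc1cc(C=O)cc(OCc2ccccc2)c1OC | intermediate
3 | 1-(benzyloxy)-5-(dichloromethyl)-2,3-dimethoxybenzene | COc1cc(C(Cl)Cl)cc(OCc2ccccc2)c1OC | intermediate
4 | 2,3-dimethoxyphenol | COc1cccc(O)c1OC | starting material
5 | 1-(benzyloxy)-5-[chloro(2,3-dimethoxyphenoxy)methyl]-2,3-dimethoxybenzene (racemic) | COc1cc(C(Cl)Oc2cccc(OC)c2OC)cc(OCc2ccccc2)c1OC | intermediate
6 | 1-(benzyloxy)-5-[bis(2,3-dimethoxyphenoxy)methyl]-2,3-dimethoxybenzene | COc1cc(C(Oc2cccc(OC)c2OC)Oc2cccc(OC)c2OC)cc(OCc2ccccc2)c1OC | intermediate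
7 | ethoxyacetylene (ethoxyethyne) | C#COCC | starting material
8 | (E)-{[3-(benzyloxy)-4,5-dimethoxyphenyl]methylidene}(2,3-dimethoxyphenyl)oxonium trifluoromethanesulfonate | COc1cc(/C=[O+]/c2cccc(OC)c2OC)cc(OCc3ccccc3)c1OC.[O-]S(=O)(=O)C(F)(F)F | intermediate
9 | (2S)-2-[3-(benzyloxy)-4,5-dimethoxyphenyl]-4-ethoxy-7,8-dimethoxy-2H-chromene | COc1cc([C@@H]2C=C(OCC)c3ccc(OC)c(OC)c3O2)cc(OCc4ccccc4)c1OC | intermediate
10 | (2S)-2-[3-(benzyloxy)-4,5-dimethoxyphenyl]-7,8-dimethoxy-2,3-dihydro-4H-chromen-4-one | COc1cc([C@@H]2CC(=O)c3ccc(OC)c(OC)c3O2)cc(OCc4ccccc4)c1OC | intermediate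
11 | (2S)-2-(3-hydroxy-4,5-dimethoxyphenyl)-7,8-dimethoxy-2,3-dihydro-4H-chromen-4-one | COc1cc([C@@H]2CC(=O)c3ccc(OC)c(OC)c3O2)cc(O)c1OC | target

**Step count**
Total steps: 5. Longest linear sequence: 5 steps (from 1).

**Steps most likely to fail**

Step 4. The ion pair may give poor facial discrimination. The ketene-oxonium ion may also be diverted, by attack of the liberated phenol or by oligomerisation of the ynol ether, before ring A closes on it. The fallback uses known chemistry, sets out from 4 and 2, and comes back at 10. Ortho-acetylation of 4 (AcOH, BF3·OEt2, 90 °C, Fries-type through the boron chelate) should give 1-(2-hydroxy-3,4-dimethoxyphenyl)ethan-1-one F1. Claisen–Schmidt condensation of this with 2 (KOH, EtOH, rt) should give (E)-3-[3-(benzyloxy)-4,5-dimethoxyphenyl]-1-(2-hydroxy-3,4-dimethoxyphenyl)prop-2-en-1-one F2. Oxa-Michael ring closure (NaOAc, EtOH, reflux) should give racemic 2-[3-(benzyloxy)-4,5-dimethoxyphenyl]-7,8-dimethoxy-2,3-dihydro-4H-chromen-4-one F3. Preparative chromatography on a polysaccharide chiral phase then delivers 10, and the unwanted enantiomer can be re-equilibrated through F2 with base and recycled.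

Step 3. The ambident phenoxide may be alkylated on carbon by the benzylic cation, and the moisture-sensitive dichloride may hydrolyse back to 2. The fallback sets out from 2 (and 4), avoids the dichloride, and comes back at 10. Condensation of 2 with 1H-benzotriazole and SOCl2 (toluene, 60 °C) should give 1-{[3-(benzyloxy)-4,5-dimethoxyphenyl](chloro)methyl}-1H-benzotriazole F4. Its SN2-type reaction with the sodium salt of 4 (NaH, DMF, rt) should give 1-{[3-(benzyloxy)-4,5-dimethoxyphenyl](2,3-dimethoxyphenoxy)methyl}-1H-benzotriazole F5. This N,O-acetal takes the place of 6 in step 4, ionised with one equivalent of Et3SiOTf by loss of benzotriazole.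

Step 5. Hydrogenolysis may run on to cleave the benzylic C2–O1 bond (ring opening to a dihydrochalcone) or to reduce the aryl ketone. The fallback sets out from 10 and comes back at 11 without a reductant: Lewis acid debenzylation with BCl3 (2 equiv) and pentamethylbenzene (3 equiv) as cation scavenger, CH2Cl2, −78 °C. It makes no new compound (entry F0).

**Further compounds**
F1 | step 4 | 1-(2-hydroxy-3,4-dimethoxyphenyl)ethan-1-one | CC(=O)c1ccc(OC)c(OC)c1O
F2 | step 4 | (E)-3-[3-(benzyloxy)-4,5-dimethoxyphenyl]-1-(2-hydroxy-3,4-dimethoxyphenyl)prop-2-en-1-one | COc1cc(/C=C/C(=O)c2ccc(OC)c(OC)c2O)cc(OCc2ccccc2)c1OC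
F3 | step 4 | racemic 2-[3-(benzyloxy)-4,5-dimethoxyphenyl]-7,8-dimethoxy-2,3-dihydro-4H-chromen-4-one | COc1cc(C2CC(=O)c3ccc(OC)c(OC)c3O2)cc(OCc4ccccc4)c1OC
F4 | step 3 | 1-{[3-(benzyloxy)-4,5-dimethoxyphenyl](chloro)methyl}-1H-benzotriazole (racemic) | COc1cc(C(Cl)n2nnc3ccccc32)cc(OCc2ccccc2)c1OC
F5 | step 3 | 1-{[3-(benzyloxy)-4,5-dimethoxyphenyl](2,3-dimethoxyphenoxy)methyl}-1H-benzotriazole (racemic) | COc1cc(C(Oc2cccc(OC)c2OC)n2nnc3ccccc32)cc(OCc2ccccc2)c1OC
F0 | step 5 | none | none
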